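Readings and results are simulated with made-up constants.

Percent of the L charged is the unit to watch in this repeat, and the decision is which set-up to charge.

| setting | maple | alder | oak | ash | north-west | north-east | south-east | east |
|---|---|---|---|---|---|---|---|---|
| L | 0.013 M | 0.013 M | 0.013 M | 0.026 M | 0.013 M | 0.013 M | 0.013 M | 0.013 M (fed, over 16.0 min) |
| J | 1.2 equiv | 0.60 equiv | 0.90 equiv | 1.2 equiv | 1.20 equiv | 1.20 equiv | 1.20 equiv (fed, over 16.0 min) | 1.20 equiv |
| remark | run made earlier | run made earlier | run made earlier | run made earlier | a closed flask charged with all of it at once and left for 20 min | a single well-mixed tank run continuously and read at steady state, 20 min in it on average | all but J at the start; J goes in evenly over 16.0 min, the run ends at 20 min | all but L at the start; L goes in evenly over 16.0 min, the run ends at 20 min |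
| time |  |  |  |  | 20 min |  | 20 min | 20 min |

| run | time / min | X / % | L / % |
|---|---|---|---|
| maple | 1.00 | 49.4 | 27.2 |
| maple | 1.33 | 59.3 | 17.4 |
| maple | 2.00 | 70.0 | 6.9 |
| maple | 3.00 | 74.0 | 2.3 |
| maple | 5.00 | 69.9 | 0.6 |
| maple | 8.00 | 59.3 | 0.3 |
| maple | 12.0 | 49.8 | 0 |
| alder | 0.833 | 27.6 | 33.3 |
| alder | 2.50 | 47.9 | 4.0 |
| alder | 5.00 | 42.7 | 0 |
| alder | 6.00 | 40.5 | 0.1 |
| alder | 10.0 | 32.7 | 0 |
| alder | 12.0 | 29.8 | 0 |
| alder | 15.0 | 27.9 | 0 |
| oak | 0.833 | 35.9 | 33.6 |
| oak | 2.50 | 63.8 | 3.8 |
| oak | 5.00 | 61.9 | 0.4 |
| oak | 6.00 | 59.1 | 0.2 |
| oak | 10.0 | 50.2 | 0 |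
| oak | 12.0 | 45.7 | 0 |
| oak | 15.0 | 42.2 | 0 |
| ash | 1.33 | 66.7 | 17.7 |
| ash | 2.50 | 77.9 | 3.6 |
| ash | 5.00 | 70.6 | 0.4 |
| ash | 8.00 | 59.1 | 0.2 |
| ash | 15.0 | 46.1 | 0.1 |

(standard deviation of a reading: 0.3 percentage points)

- the stated concentrations are those of everything mixed, before any reaction; amounts are the same in each set-up
- the analysis behind the earlier runs scatters by 0.3 percentage points, standard deviation
- the feed brings no volume worth counting
- the earlier runs were made in a closed, stirred flask

- the set-up with the highest amount of X at the outlet or at the end, in percent of the L put in ("none" if the first two lie within 2 percentage points) (north-west / north-east / south-east / east / none)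
- amount of X at the outlet or at the end, in percent of the L put in, north-west
- amount of X at the outlet or at the end, in percent of the L put in, north-east
- amount of X at the outlet or at the end, in percent of the L put in, south-east
- amount of X at the outlet or at the end, in percent of the L put in, east

In the alder run, X reads 42.7%, 32.7% and 27.9% at 5.00 min, 10.0 min and 15.0 min. The later drop is 0.480 of the earlier one, so the curve is levelling, and continuing that series puts the alder level near 23.5%. Alder carries 0.60 equiv of J, so I scale this reading to a fully converted charge and get a level of 39.1%. The same drops give the fade half-life 4.72 min, the time in which the X above its level falls to a half; it is a relaxation half-life.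

Now I solve the two ends, taking L as turned into X on arrival. Charged at once, north-west starts with its whole excess over the level and keeps 42.3% at 20 min. Fed evenly over 16.0 min, east holds X of every age from 4.00 min to 20 min. Averaging the fade over those ages leaves an excess of 13 percentage points, so my east figure is 52.1%, more than north-west. I would charge east and read it at 20 min, without letting it stand.

The forecast names east too, and its grounds for east are that “J is always in excess and the product is younger on average”. It gives 40.5%, 42%, 13% and 47% for north-west, north-east, south-east and east, so my east figure is higher than its own.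

The flask gives 42.4%, 48.0%, 40.5% and 52.8% in that order, with east highest.

    L → G (k = 1.30 /min)
    J + G → X (k = 222 /M/min)
    X ⇌ D (K = 1.48, k = 0.0980 /min)
    G → Q (k = 0.0300 /min)

East ends 14 points above the level read from alder. The neighbour is the same east flask read at 30 min, which is 2.12 fade half-lives later. That leaves 3.2 points of excess, so X should stand at 42.3%. The neighbour holds 42.3% of X, with D at 55.9%.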